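## The problem

The locants used throughout are: C1 benzoyl-bearing bridgehead (benzoyl carbonyl C16), C2 and C4 the ketones on either side of quaternary C3, C5 geranyl-bearing bridgehead, C6 (CH2), C7 (CH), C8 (CMe2), C9 bridging ketone, C10 (CH2 on C7), C11 (CH bonded to C3), C12 (CMe2), C13 (CH carrying the carbinol carbon C15), C14 (CH2 on C3).

Target 15 is a cage. Ring A (C1–C2–C3–C4–C5–C9) and ring B (C1–C9–C5–C6–C7–C8) form a bicyclo[3.3.1]nonane-2,4,9-trione; C3 and C7 are tied across it by the two-carbon bridge C10–C11 (a homoadamantane), and a cyclopentane (C3–C11–C12–C13–C14) is fused on the C3–C11 bond. Five carbons are fully substituted (C1, C3, C5, C8, C12), and the C1–C8 bond joins two of them. Of the six stereocentres, C1, C3, C5 and C7 are locked together by the cage: once C5 and C7 are set so that C10 stands over ring A, C1 and C3 can form in one sense only. C11 and C13 are not dictated by the cage and depend on how the cyclopentane is closed. The two trisubstituted alkenes of the geranyl chain (acid, electrophiles, hydrogen-atom donors), the tertiary alcohol (dehydration) and the 1,3-diketone units lying between quaternary carbons (retro-Claisen cleavage by hydroxide or alkoxide) limit the reagents that can be used late. The feature that opens the route is ring B: benzoyl-bearing C1 sits next to the CMe2 carbon C8, and C6–C7–C8 with its C10–C12 branch is a lavandulyl unit hanging from C5, so cutting C1–C8 leaves an enol carbon and a tertiary cation that an isopropenyl group can supply. Two traps follow: the cation reaches C3, the better enol carbon, as easily as C1, and on an aromatic precursor an electrophile cannot tell a prenyl-bearing from a geranyl-bearing carbon. Both are answered here by a chlorine atom at C3.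

## Retrosynthesis

**C15–O.** Target 15 is cut at the C15–O bond to the isopropenyl cage 13; the hydroperoxide 14 lies on the way. Oxygenating C15 during the radical cascade was the neighbouring option, but dioxygen or a nitroxide would also intercept the C12 radical before the cyclopentane closes. A separate Markovnikov hydration only has to tell a 1,1-disubstituted alkene from the two trisubstituted geranyl alkenes.

**C3–C11 and C12–C13.** Both bonds of 13 are cut together, leading to the bicyclic enol 12 with prenyl groups on C3 and C7. This removes two rings and three stereocentres (C3, C11, C13) in one operation. Forming C3–C11 alone would leave a tertiary centre at C12 to be activated a second time. The forward reaction is an oxidative radical bicyclisation. It needs the C7 prenyl group on the ring A side (endo) and a defined face of its alkene at C11.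

**C3–H back to C3–Cl.** Enol 12 is derived from the chloride 11. The chlorine is not needed in 12, but it is needed in everything before it. In 11 and 10 it makes C3 quaternary, so that C1 is the only enol carbon in the key step. In 5 and 7 it occupies the ring carbon that must not be dialkylated. Zinc removes it without touching the alkenes.

**C1–C8 (key disconnection).** Chloride 11 is cut between the two fully substituted carbons C1 and C8, giving the monocyclic trione 10 with an isopropenyl group. Cutting C1–C16 instead would demand a late bridgehead acylation next to C8. Cutting C5–C6 or C7–C8 would break up the lavandulyl unit, which is available as one enantiopure block. The precursor 10 has one ring and one stereocentre fewer than 11. The forward step must activate one alkene out of five, alkylate carbon and not oxygen, and accept the C7 prenyl group in the axial position of the new ring.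

**C3–C14.** Trione 10 is cut at the prenyl group to the chloro enol 8 and prenyl bromide 9. C3 of 8 is the only enol carbon without an acyl group, so the forward C-allylation has one site. The C3 configuration is irrelevant because the centre is made planar again in steps 8 and 9.

**C5–C6.** Chloro enol 8 is cut to the aromatic chloride 7 and (S)-lavandulyl triflate 3. Alkylative dearomatisation is the only direct way to a ring carbon carrying two different chains. With C3 chlorinated and C1 acylated, C5 is the one ring carbon likely to react. C5 becomes a stereocentre here under no useful control from the remote C7, so 8 has to be separated from its C5 epimer.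

**C5–geranyl and C3–Cl.** Compound 7 comes from chloride 5 and geranyl bromide 6 by C-alkylation of the one free ring carbon, and 5 from 2,4,6-trihydroxybenzophenone 4 by monochlorination. Chlorine goes in first because the two free positions of 4 are equivalent, so no regiochemical question arises at any later alkylation.

**Lavandulyl block.** Triflate 3 comes from (S)-lavandulol 2, and 2 from racemic lavandulol 1 by lipase resolution. The C7 stereocentre of the target is bought in this way and never touched again.

## Roads not taken

**Alternative 1:** The seven-membered ring C3–C4–C5–C6–C7–C10–C11 would be cut at C10–C11 and C6–C7. In the forward sense the siloxy vinylcyclopropane A2 and the terminal alkyne A3 would combine under [Rh(CO)2Cl]2 (monovalent rhodium) in a (5+2) cycloaddition to give the cycloheptadiene A1, with C3=C4 as a silyl enol ether.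
- Merits: it is convergent, C13 is in place before the cycloaddition, and C11 is set in a ring-forming step under the influence of C13. These are the two centres the chosen plan leaves to a cascade.
- Weak points: A1 has neither ring A nor ring B. C2 has still to be attached to C3; C1–C2, C5–C9, the geranyl group and the benzoyl group are all missing; the three quaternary centres C1, C3 and C5 remain; and the C7=C10 alkene must be reduced from the correct face.
- Comparison: this road is better for the security of C11 and C13. The chosen plan sets against that a much shorter sequence (10 steps) in which C1, C3 and C5 are made by alkylating a flat, symmetrical ring and the benzoyl group is present from the first compound.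

**Alternative 2:** The cyclopentane would be cut at C12–C13. The diazo ester A5 would give a rhodium carbenoid at C13 with Rh2(O2CCPh3)4 (divalent rhodium), which inserts into the tertiary C–H bond of the isopropyl group on C11 to give the cyclopentane triester A4.
- Merits: 1,5-insertion into a tertiary C–H bond is among the most dependable ways to make a CMe2 quaternary carbon. The C13 ester is a direct precursor of the carbinol, and the C11/C13 relationship is set in a compact transition state.
- Weak points: A4 holds only five of the fourteen cage carbons. The two identical tert-butyl esters on C3 must later be told apart as C2 and C4, and the seven-membered ring and rings A and B would all remain.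
- Comparison: it is better than the chosen plan in making C12 and C13 without any ambiguity. The chosen plan forms the same C12–C13 bond by a 5-exo radical closure in the step that also makes C3–C11, at the price of less certain stereocontrol.

**Alternative 3:** The cage would be cut at C4–C5 and C1–C2. In one pot, the C5 silyl enol ether of A7 would be C-acylated by its C4 acid chloride under ZnCl2, and KN(SiMe3)2 would then drive a Dieckmann closure of C1 onto the C2 pentafluorophenyl ester. The product is the caged trione A6, which lacks the benzoyl group.
- Merits: two rings close in one operation; C11, C13 and C7 are fixed beforehand; the tether allows only one face at C5; and the C- against O-alkylation question at C1–C8 never arises because ring B is preformed.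
- Weak points: A7 is itself a long synthesis (a cyclopentane with a quaternary C3 carrying two different acyl groups, joined to a substituted cyclohexanone). The acylation must create quaternary C5 against a crowded partner. A6 still needs a benzoyl group at bridgehead C1, next to the C8 methyl groups, where enolisation is impossible and metallation is hindered.
- Comparison: this road is stronger on stereochemical security and on the C1–C8 bond. The chosen plan is far shorter and avoids the late bridgehead acylation.

Key step: step 7

Assumption: Candida antarctica lipase B is taken to acetylate (R)-lavandulol faster than the (S)-enantiomer, so that the alcohol left beyond half conversion is 2; if the preference were the opposite, the ester fraction would be methanolysed and used instead.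

Remark: 10 and 11 are carried as mixtures of C3 epimers (C3 is made planar again in steps 8 and 9), so C3 has no descriptor in their SMILES. Enols are drawn as one tautomer, and CIP descriptors refer to the drawn form; they change between 11, 12 and 13 only because priorities change.

## Route

Step 1
Reactants: 1 (±)-lavandulol, (RS)-5-methyl-2-(prop-1-en-2-yl)hex-4-en-1-ol
Product: 2 (S)-lavandulol
Conditions: Novozym 435 (immobilised Candida antarctica lipase B), vinyl acetate, hexane, rt, taken past half conversion; chromatography
Reagents that add atoms: none
Why: Lipase-catalysed acylative kinetic resolution with an irreversible acyl donor; the faster-reacting (R)-alcohol is removed as its acetate, and running past half conversion should leave 2 in high enantiomeric purity at some cost in yield. The C7 stereocentre of the whole route is fixed here.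

Step 2
Reactants: 2 (S)-lavandulol
Product: 3 (S)-lavandulyl triflate, (2S)-5-methyl-2-(prop-1-en-2-yl)hex-4-en-1-yl trifluoromethanesulfonate
Conditions: (CF3SO2)2O, 2,6-lutidine, CH2Cl2, −78 °C; cold pentane filtration, used at once
Reagents that add atoms: trifluoromethanesulfonic anhydride, O=S(=O)(OS(=O)(=O)C(F)(F)F)C(F)(F)F
Why: O-Sulfonylation of a primary alcohol; low temperature and a hindered base keep the homoallylic triflate from ionising, and the stereocentre is not involved.

Step 3
Reactants: 4 2,4,6-trihydroxybenzophenone
Product: 5 3-chloro-2,4,6-trihydroxybenzophenone
Conditions: SO2Cl2 (1.0 equiv), Et2O, 0 °C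
Reagents that add atoms: sulfuryl chloride, O=S(=O)(Cl)Cl
Why: Electrophilic aromatic chlorination; the two free ring positions of 4 are equivalent, so one equivalent gives a single monochloride, and the chlorine slows a second substitution.

Step 4
Reactants: 5 3-chloro-2,4,6-trihydroxybenzophenone; 6 geranyl bromide
Product: 7 3-chloro-5-geranyl-2,4,6-trihydroxybenzophenone
Conditions: 6 (1.0 equiv), 10% aq. KOH, 0 °C to rt
Reagents that add atoms: none
Why: C-Alkylation of a phloroglucinol anion by an allylic bromide; C5 is the only unsubstituted ring carbon, water favours C- over O-alkylation, and the chlorine-bearing C3 is the poorer nucleophile.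

Step 5
Reactants: 7 3-chloro-5-geranyl-2,4,6-trihydroxybenzophenone; 3 (S)-lavandulyl triflate
Product: 8 dearomatised chloro enol (5S,7R): C5 carries geranyl and lavandulyl; C4 ketone; C3(Cl)=C2(OH); C1(benzoyl)=C9(OH)
Conditions: LiN(SiMe3)2 (3.1 equiv), THF, −78 °C; 3 (1.2 equiv), −78 to 0 °C; aq. NH4Cl; separation of the C5 epimers by preparative HPLC
Reagents that add atoms: none
Why: Alkylative dearomatisation of an acylphloroglucinol; the lithium trianion attacks the primary triflate through C5, the most electron-rich ring carbon (C3 carries chlorine, C1 the benzoyl group), which becomes quaternary. C7 is carried over from 3; C5 forms with little induction expected from the remote C7, so both epimers should arise and the (5S,7R) isomer is isolated.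

Step 6
Reactants: 8 dearomatised chloro enol (5S,7R); 9 prenyl bromide
Product: 10 trione with C3(Cl)(prenyl) and the enolised benzoyl triketone at C1 (5S,7R; both C3 epimers)
Conditions: LiN(SiMe3)2 (2.05 equiv), THF, −78 °C; 9 (1.2 equiv), −78 to −20 °C; aq. NH4Cl
Reagents that add atoms: none
Why: C-Allylation of a 2-chloro-1,3-diketone enolate; in the dianion of 8, C3 is the only enol carbon that bears no acyl group. A non-nucleophilic amide base at low temperature is used because alkoxide or hydroxide would open the resulting α-chloro diketone (retro-Claisen, quasi-Favorskii); the new C3 centre need not be controlled.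

Step 7
Reactants: 10 trione with C3(Cl)(prenyl) (5S,7R)
Product: 11 bicyclo[3.3.1]nonane-2,4,9-trione (1S,5S,7R; both C3 epimers) with 1-benzoyl 3-chloro 5-geranyl 8,8-dimethyl 3,7-diprenyl substitution
Conditions: [N,N'-bis(3,5-di-tert-butylsalicylidene)-1,2-cyclohexanediaminato]cobalt (divalent cobalt, 5 mol%), N-fluoro-2,4,6-trimethylpyridinium triflate (1.5 equiv), PhSiH3 (1.2 equiv), (CF3)2CHOH–CH2Cl2, 0 °C
Reagents that add atoms: none
Why: Proposed new method: the divalent cobalt salen complex is oxidised by the N-fluoropyridinium salt and turned by PhSiH3 into a trivalent cobalt hydride, which transfers a hydrogen atom to the CH2 terminus of the isopropenyl group; the tertiary C8 radical is captured by cobalt and oxidised to a tetravalent alkylcobalt, a tertiary cation equivalent, which is displaced by the enol carbon C1 of the benzoyl triketone (C1–C8 bond, proton taken up by 2,4,6-trimethylpyridine). The closest known reactions are the acid-mediated cation–enol cyclisation of dearomatised acylphloroglucinols and the cobalt salen MHAT radical–polar crossover hydroalkoxylation, hydroarylation and polyene cyclisation of 1,1-disubstituted alkenes; capture by an enol carbon is the extension. Ring B closes by a six-membered attack of the ring enol on the cation (enol double bond inside the new ring), with C6 axial on ring A. The new centre C1 is controlled by C5, because the three-atom tether can bring C8 only to the face of C1 on which C6 stands; the (5S,7R) relationship then leaves the C7 prenyl group axial on ring B, over ring A, as the cage requires. Alkene selectivity rests on hydrogen-atom transfer being much faster to the 1,1-disubstituted alkene than to the four trisubstituted ones. Site selectivity rests on the chlorine: C3 is quaternary and C4 cannot enolise, so C1 is the only enol carbon within reach. C- against O-alkylation is the open point; capture by O9 would give a tertiary-alkyl enol ether of a strong vinylogous acid that can re-ionise in hexafluoroisopropanol, whereas the C–C bond, once formed, stays.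

Step 8
Reactants: 11 bicyclic C3 chloride (1S,5S,7R)
Product: 12 bicyclic enol (1R,5R,7R): 1-benzoyl-5-geranyl-4-hydroxy-8,8-dimethyl-3,7-diprenylbicyclo[3.3.1]non-3-ene-2,9-dione
Conditions: Zn dust, AcOH, rt
Reagents that add atoms: none
Why: Reductive dehalogenation of an α-chloro-1,3-diketone through its zinc enolate; it returns the C3 enol and erases the C3 stereocentre, while alkenes, the aryl ketone and the bridgehead triketone are inert to zinc in acetic acid at room temperature.

Step 9
Reactants: 12 bicyclic enol (1R,5R,7R)
Product: 13 isopropenyl cage (1S,3S,5R,7R,11R,13R): the skeleton of 15 with C13 carrying prop-1-en-2-yl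
Conditions: Mn(OAc)3·2H2O (2.2 equiv), Cu(OAc)2·H2O (1.0 equiv), degassed AcOH, rt
Reagents that add atoms: none
Why: Oxidative free-radical cyclisation with manganese triacetate: the trivalent manganese enolate of 12 gives the C3 radical, which adds across the bicycle to C11 of the axial C7 prenyl group; the C12 radical then closes 5-exo-trig onto C13 of the C3 prenyl group, and copper diacetate oxidises the C15 radical to the isopropenyl group. C3 can bond only through its endo face; C11 should form with the bridge twisted so that C11 leans to the C6 side, away from the equatorial C8 methyl, which turns C12 to the C2 side as the target requires; C13 follows from the 5-exo closure with the C15 terminus on the outer face, cis to H11.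

Step 10
Reactants: 13 isopropenyl cage (1S,3S,5R,7R,11R,13R)
Product: 15 target cage trione (1S,3S,5R,7R,11R,13S), via C15 hydroperoxide 14 (not isolated)
Conditions: Co(acac)2 (20 mol%), PhSiH3, O2 (1 atm), i-PrOH–THF, 0 °C to rt; then PPh3
Reagents that add atoms: dioxygen, O=O
Why: Mukaiyama hydration (hydrogen-atom transfer from a cobalt hydride, capture of the C15 radical by O2, reduction of hydroperoxide 14); transfer to the 1,1-disubstituted alkene is faster than to the two trisubstituted geranyl alkenes, and Markovnikov selectivity puts oxygen on C15. No stereocentre is formed or disturbed.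

## Compound list

1 | (±)-lavandulol, (RS)-5-methyl-2-(prop-1-en-2-yl)hex-4-en-1-ol | CC(C)=CCC(CO)C(C)=C | starting material
2 | (S)-lavandulol | OC[C@@H](CC=C(C)C)C(C)=C | intermediate
3 | (S)-lavandulyl triflate | FC(F)(F)S(=O)(=O)OC[C@@H](CC=C(C)C)C(C)=C | intermediate
4 | 2,4,6-trihydroxybenzophenone | O=C(c1ccccc1)c1c(O)cc(O)cc1O | starting material
5 | 3-chloro-2,4,6-trihydroxybenzophenone | O=C(c1ccccc1)c1c(O)cc(O)c(Cl)c1O | intermediate
6 | geranyl bromide, (2E)-1-bromo-3,7-dimethylocta-2,6-diene | CC(C)=CCC/C(C)=C/CBr | starting material
7 | 3-chloro-5-geranyl-2,4,6-trihydroxybenzophenone | CC(C)=CCC/C(C)=C/Cc1c(O)c(Cl)c(O)c(C(=O)c2ccccc2)c1O | intermediate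
8 | dearomatised chloro enol (5S,7R): (6S)-4-benzoyl-2-chloro-6-geranyl-3,5-dihydroxy-6-[(2R)-5-methyl-2-(prop-1-en-2-yl)hex-4-en-1-yl]cyclohexa-2,4-dien-1-one | CC(C)=CCC/C(C)=C/C[C@@]1(C[C@@H](CC=C(C)C)C(C)=C)C(=O)C(Cl)=C(O)C(C(=O)c2ccccc2)=C1O | intermediate
9 | prenyl bromide | CC(C)=CCBr | starting material
10 | key-step precursor (5S,7R; C3 epimers): 4-benzoyl-2-chloro-6-geranyl-5-hydroxy-6-lavandulyl-2-prenylcyclohex-4-ene-1,3-dione | CC(C)=CCC/C(C)=C/C[C@@]1(C[C@@H](CC=C(C)C)C(C)=C)C(=O)C(Cl)(CC=C(C)C)C(=O)C(C(=O)c2ccccc2)=C1O | intermediate
11 | key-step product (1S,5S,7R; C3 epimers): 1-benzoyl-3-chloro-5-geranyl-8,8-dimethyl-3,7-diprenylbicyclo[3.3.1]nonane-2,4,9-trione | CC(C)=CCC/C(C)=C/C[C@@]12C[C@@H](CC=C(C)C)C(C)(C)[C@](C(=O)c3ccccc3)(C2=O)C(=O)C(Cl)(CC=C(C)C)C1=O | intermediate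
12 | bicyclic enol (1R,5R,7R): 1-benzoyl-5-geranyl-4-hydroxy-8,8-dimethyl-3,7-diprenylbicyclo[3.3.1]non-3-ene-2,9-dione | CC(C)=CCC/C(C)=C/C[C@@]12C[C@@H](CC=C(C)C)C(C)(C)[C@](C(=O)c3ccccc3)(C2=O)C(=O)C(CC=C(C)C)=C1O | intermediate
13 | isopropenyl cage (1S,3S,5R,7R,11R,13R): skeleton of 15 with prop-1-en-2-yl on C13 | CC(C)=CCC/C(C)=C/C[C@@]12C[C@H]3C[C@@H]4C(C)(C)[C@@H](C(C)=C)C[C@]4(C1=O)C(=O)[C@@](C(=O)c1ccccc1)(C2=O)C3(C)C | intermediate
14 | C15 hydroperoxide of the cage (1S,3S,5R,7R,11R,13S) | CC(C)=CCC/C(C)=C/C[C@@]12C[C@H]3C[C@@H]4C(C)(C)[C@@H](C(C)(C)OO)C[C@]4(C1=O)C(=O)[C@@](C(=O)c1ccccc1)(C2=O)C3(C)C | intermediate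
15 | target, CNP0164095.2 (1S,3S,5R,7R,11R,13S): 1-benzoyl-5-geranyl-13-(2-hydroxypropan-2-yl)-8,8,12,12-tetramethyl cage trione in the C1–C16 numbering | CC(C)=CCC/C(C)=C/C[C@@]12C[C@H]3C[C@@H]4C(C)(C)[C@@H](C(C)(C)O)C[C@]4(C1=O)C(=O)[C@@](C(=O)c1ccccc1)(C2=O)C3(C)C | target

Total step count: 10. Longest linear sequence: 8 steps (4 to 15 through steps 3–10; equally 1 to 15 through steps 1, 2 and 5–10).

## Least certain steps

**Step 7 (key step; the one proposed new method).** The most likely failure is capture of the C8 cation equivalent by the enol oxygen O9 instead of C1. O-Alkylation needs no crowded transition state, whereas the C1–C8 bond joins two fully substituted carbons with the C7 prenyl group forced axial. Fluorination of the enol by the N-fluoropyridinium salt is a second danger. Fallback (known chemistry): setting out from 10, the cation is generated by Markovnikov protonation in formic acid at room temperature. This is the acid-mediated cation–enol cyclisation known for dearomatised acylphloroglucinols. Under these reversible conditions the cyclic enol ether F1, formed by O9 capture, should re-ionise and drain into the C-alkylated trione, and the route is rejoined at 11. F1 isolated from the cobalt reaction can be put through the same treatment.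

**Step 5.** The most likely failure is O-alkylation and low conversion. A β-branched primary triflate has to be attacked by a ring carbon that becomes quaternary, and the homoallylic triflate can ionise with participation of its isopropenyl group. Fallback: the order of the two C5 alkylations is reversed. Setting out from 5, triflate 3 alkylates the unsubstituted ring carbon (LiN(SiMe3)2, THF), an easier substitution that restores the aromatic ring, to give the aromatic lavandulyl chloride F2. F2 is then dearomatised with the reactive allylic bromide 6 (LiN(SiMe3)2, THF), and after separation of the C5 epimers the route is rejoined at 8.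

**Step 6.** The most likely failure is O-prenylation of the ambident chloro enolate, whose carbon nucleophilicity is lowered by chlorine; dehydrochlorination of 10 by excess base is a lesser danger. Fallback: the C–C bond is made on the chlorine-free enol and chlorine is put back afterwards. Setting out from 8, zinc in acetic acid gives the dechlorinated trione F3. F3 is C-prenylated at its free enol carbon with 9 in aqueous KOH to the C3-prenyl enol F4. N-Chlorosuccinimide in CH2Cl2 at 0 °C then chlorinates C3 of F4, the usual reaction of a 2-alkyl-1,3-diketone, and the route is rejoined at 10.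

**Step 9.** The most likely failure is loss of the cascade's selectivity. Divalent copper can oxidise the C12 radical before the cyclopentane closes. The face selectivity at C11 may also be low, because the required mode turns C12 toward the side of the C8 methyl groups. Fallback: the chlorine of 11 is used as the radical source, so no oxidant is present. Setting out from 11, CuCl (monovalent copper, 30 mol%) with tris(2-pyridylmethyl)amine in 1,2-dichloroethane at rt to 40 °C should start an atom-transfer radical cyclisation that ends by chlorine transfer to C15, giving the tertiary chloride F5. Silver-assisted hydrolysis of F5 (AgOSO2CF3, 2,6-lutidine, acetone–water) then rejoins the route at 15. The lower temperature should also favour the better-organised addition mode at C11.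

**Step 10.** The most likely failure is loss of chemoselectivity. The isopropenyl group sits next to the quaternary C12, and hydrogen-atom transfer to the unhindered terminal alkene of the geranyl chain may compete. Fallback: oxygen is placed on C15 during the cascade. Setting out from 12, PhI(OAc)2 and TEMPO (THF, −78 °C to rt) trigger the same bicyclisation, with the C15 radical trapped as the alkoxyamine F6. Zinc in acetic acid cleaves the N–O bond of F6, and the route is rejoined at 15.

## Further compounds

F1 | step 7 | cyclic enol ether from O9 capture of the C8 cation (2,2-dimethyl-3-prenyl dihydropyran fused at C5–C9; C3 epimers) | CC(C)=CCC/C(C)=C/C[C@]12C[C@@H](CC=C(C)C)C(C)(C)OC1=C(C(=O)c1ccccc1)C(=O)C(Cl)(CC=C(C)C)C2=O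
F2 | step 5 | 3-chloro-2,4,6-trihydroxy-5-[(2R)-5-methyl-2-(prop-1-en-2-yl)hex-4-en-1-yl]benzophenone | O=C(c1ccccc1)c1c(O)c(Cl)c(O)c(C[C@@H](CC=C(C)C)C(C)=C)c1O
F3 | step 6 | dechlorinated trione (5S,7R): 4-benzoyl-6-geranyl-3,5-dihydroxy-6-lavandulylcyclohexa-2,4-dien-1-one | CC(C)=CCC/C(C)=C/C[C@@]1(C[C@@H](CC=C(C)C)C(C)=C)C(=O)C=C(O)C(C(=O)c2ccccc2)=C1O
F4 | step 6 | C3-prenyl enol (5S,7R): 4-benzoyl-6-geranyl-3,5-dihydroxy-6-lavandulyl-2-prenylcyclohexa-2,4-dien-1-one | CC(C)=CCC/C(C)=C/C[C@@]1(C[C@@H](CC=C(C)C)C(C)=C)C(=O)C(CC=C(C)C)=C(O)C(C(=O)c2ccccc2)=C1O
F5 | step 9 | C15 tertiary chloride of the cage (2-chloropropan-2-yl on C13) | CC(C)=CCC/C(C)=C/C[C@@]12C[C@H]3C[C@@H]4C(C)(C)[C@@H](C(C)(C)Cl)C[C@]4(C1=O)C(=O)[C@@](C(=O)c1ccccc1)(C2=O)C3(C)C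
F6 | step 10 | C15 O-(2,2,6,6-tetramethylpiperidin-1-yl) ether of the cage | CC(C)=CCC/C(C)=C/C[C@@]12C[C@H]3C[C@@H]4C(C)(C)[C@@H](C(C)(C)ON5C(C)(C)CCCC5(C)C)C[C@]4(C1=O)C(=O)[C@@](C(=O)c1ccccc1)(C2=O)C3(C)C
A1 | alternative 1 | cyclopentane-fused cycloheptadiene tert-butyldimethylsilyl enol ether with the C8–C1–C9 methyl ester chain on C7 | CC(C)(C)[Si](C)(C)OC1=C2C[C@H](C(C)(C)O[Si](CC)(CC)CC)C(C)(C)[C@H]2C=C(C(C)(C)CC(=O)OC)CC1
A2 | alternative 1 | 1-(tert-butyldimethylsilyloxy)-1-(cyclopent-1-enyl)cyclopropane with gem-dimethyl C12 and the triethylsilyl-protected carbinol on C13 | CC(C)(C)[Si](C)(C)OC1(CC1)C1=CC(C)(C)[C@@H](C(C)(C)O[Si](CC)(CC)CC)C1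
A3 | alternative 1 | methyl 3,3-dimethylpent-4-ynoate | C#CC(C)(C)CC(=O)OC
A4 | alternative 2 | cyclopentane triester with CMe2 at C12 | COC(=O)[C@H]1CC(C(=O)OC(C)(C)C)(C(=O)OC(C)(C)C)[C@H](CCO[Si](C)(C)C(C)(C)C)C1(C)C
A5 | alternative 2 | α-diazo methyl ester with the isopropyl group on C11 and the di-tert-butyl malonate at C3 | COC(=O)C(=[N+]=[N-])CC(C(=O)OC(C)(C)C)(C(=O)OC(C)(C)C)[C@H](CCO[Si](C)(C)C(C)(C)C)C(C)C
A6 | alternative 3 | caged trione lacking the benzoyl group, carbinol as triethylsilyl ether | CC(C)=CCC/C(C)=C/C[C@@]12C[C@H]3C[C@@H]4C(C)(C)[C@@H](C(C)(C)O[Si](CC)(CC)CC)C[C@]4(C1=O)C(=O)[C@@H](C2=O)C3(C)C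
A7 | alternative 3 | ring B trimethylsilyl enol ether tethered through C10 to the cyclopentane whose C3 carries the C4 acid chloride and the C2 pentafluorophenyl ester | CC(C)=CCC/C(C)=C/CC1=C(O[Si](C)(C)C)CC(C)(C)[C@H](C[C@@H]2C(C)(C)[C@@H](C(C)(C)O[Si](CC)(CC)CC)C[C@]2(C(Cl)=O)C(=O)Oc2c(F)c(F)c(F)c(F)c2F)C1
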